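**Remark (assumption):** The SMILES contains no stereocentre, no stereogenic double bond and no hindered axis. The target (5-O-acetylhiascic acid, C26H22O12) is therefore achiral, and "single enantiomer" asks for nothing beyond the constitution. The ketene-acetal geometry of dienes 5 and 11 is drawn as (1Z); it has no bearing on the outcome.

## Analysis of the target

The target is a linear tridepside: three orsellinate-type benzene rings joined head to tail by two aryl ester bonds, with no stereocentre. Numbering used here: in ring A (the acetate-bearing ring) C1 carries the ester carbonyl, C2 an OH, C3 an H, C4 an OH, C5 the OAc and C6 the CH3. Ring B (primed) is acylated on O4' by ring A. Ring C (double primed) is acylated on O4'' by ring B and carries the free CO2H on C1''.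

The sensitive groups are the two depside esters and the aryl acetate (base, nucleophiles, transesterification). The O5 acetate sits next to the free O4–H and can migrate under base. The 2-hydroxy-6-methylbenzoic acid of ring C decarboxylates on heating.

The difficulty is ring A. It is pentasubstituted, and of the five phenolic oxygens of the molecule exactly one (O5) is acetylated, although its neighbour O4 is the more acidic and less hindered. The acyl carbons of rings A and B are each flanked by two ortho substituents, so classical depside esterification is slow.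

The feature that invites the chosen move: in ring A, C1 and C6 with their exocyclic carbons (carboxyl C and CH3) are the four carbons of a but-2-ynoate. C2–C5 with O2, O4 and O5 are the four carbons of a 4-acetoxy-3-oxobutanoate. Ring B shows the same partition (C1'/C6' against C2'–C5'). Each of these rings can therefore be grown on the phenol oxygen of its neighbour by a [4+2] benzannulation, with the acetate already bound to the carbon that becomes C5.

## Retrosynthetic reasoning

**14 from 13.** Only the C1'' carboxyl is masked, as a benzyl ester. It is removed last by neutral hydrogenolysis, which touches neither the aryl esters nor the acetate and avoids any base that could move the acetyl group from O5 to O4.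

**13 from 8 and 11 (ring A, bonds C1–C2 and C5–C6).** Ring A is cut across C1–C2 and C5–C6 in a retro-Diels–Alder sense. This gives the aryl but-2-ynoate 8 (C1, C6, the carboxyl carbon and the methyl group) and the diene 11 (C2–C5 with O2, O4 and the O5 acetate). The cut is made here because it removes the pentasubstituted ring, the hindered A–B ester formation and the O4/O5 differentiation in one operation. The forward reaction has to join the nucleophilic diene terminus C4 to the methyl-bearing alkyne carbon and then aromatise the cycloadduct 12 without losing the acetate.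

**11 from 10 from 9.** The diene is the bis-silyl dienol ether of the β-keto ester 10. Compound 10 is the acetate-substitution product of the commercial chloride 9. The acetate is installed here on an sp3 carbon, with no regiochemical choice.

**8 from 7 and 3 (bond O4'–C(=O)).** The A–B ester oxygen is acylated not by a 2,6-disubstituted benzoic acid but by the unhindered acid 3. In 7 only O4'–H is free of an intramolecular hydrogen bond, so no phenol protection is needed.

**7 from 4 and 5 (ring B, bonds C1'–C2' and C5'–C6').** Ring B is cut in the same way into the aryl but-2-ynoate 4 and the commercial parent diene 5, through the cycloadduct 6. This rehearses the key reaction on a simpler substrate and delivers the didepside 7 with both ring-B hydroxyl groups free.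

**4 from 2 and 3; 2 from 1.** Ring C is the only ring bought as an arene. Acid 1 is benzylated on the carboxyl group to give 2, whose free O4''–H is acylated by 3. The benzyl ester is the only protecting group of the route.

## Alternatives that were turned down

**Alternative 1:** The textbook route cuts the ester bond between the ring-A carbonyl and O4' (and, one stage earlier, the B–C ester bond in the same way). The forward key step is acylation of O4'–H of 7 by activated 5-acetoxy-2,4-bis(benzyloxy)-6-methylbenzoic acid A1 to give the protected tridepside A2, followed by hydrogenolysis. It was turned down because A1 holds the whole problem. Its C5 oxygen has to be put onto an orsellinate nucleus in which C3 (between two oxygens) and C5 (between O and CH3) compete. Its three oxygens then have to be told apart, and its acyl carbon is flanked by OBn and CH3 and deactivated by three donors. A1 alone would need about as many steps as the whole route proposed here. The ring-B acid needs its own protecting-group pattern, and the activation that the hindered acid demands puts the acetate at risk.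

**Alternative 2:** A biosynthesis-like late oxygenation cuts the C5–O bond of ring A. The forward key step is oxidation of the only free resorcinol ring of benzyl gyrophorate A3 (from 8 and 5) and reduction to benzyl hiascate A4, followed by acetylation of O5. It was turned down for three reasons. C3 and C5 of ring A are both ortho/para-activated, and nothing in the substrate favours C5. In A4 the O4–H is more acidic and less hindered than O5–H, so mono-acetylation is expected at the wrong oxygen or as a mixture. And the key step forms a single C–O bond, so the tridepside skeleton would still have to be built in full beforehand.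

**Alternative 3:** A polyketide-type closure cuts ring A at C1–C6 (aldol) and at the ester C–O bond (ketene trapping). The forward key step is thermolysis of the dioxinone A5 to an acylketene, trapping by O4'–H of 7 to give the aryl 6-acetoxy-3,5,7-trioxooctanoate A6, and base-mediated aldol condensation and aromatisation. It was turned down because A6 is an aryl ester. The C5 enol oxygen can attack C1 and expel the aryloxide of 7, a far better leaving group than an alkoxide, which gives the pyranone A7 and returns 7. In addition the acetate of A6 sits on a carbon between two ketones, where the base needed for the aldol step promotes acyl transfer. A5 itself would need about five steps.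

Key step: step 7

## Route

**Step 1**
Reactants: 1 orsellinic acid (2,4-dihydroxy-6-methylbenzoic acid)
Product: 2 benzyl orsellinate (benzyl 2,4-dihydroxy-6-methylbenzoate)
Conditions: BnBr, KHCO3, DMF, rt
Reagents that add atoms: benzyl bromide, BrCc1ccccc1
Why: Carboxylate O-alkylation (SN2); hydrogencarbonate deprotonates only the carboxylic acid, so both phenols stay free, and room temperature avoids decarboxylation.

**Step 2**
Reactants: 2 benzyl orsellinate; 3 but-2-ynoic acid
Product: 4 benzyl 4-(but-2-ynoyloxy)-2-hydroxy-6-methylbenzoate
Conditions: DCC, DMAP (5 mol%), CH2Cl2, 0 °C to rt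
Reagents that add atoms: none
Why: Steglich esterification, the usual way to aryl alk-2-ynoates; O2''–H is hydrogen-bonded to the ester carbonyl and hindered, so acylation should occur at O4'' only, and a low DMAP loading at 0 °C keeps phenol conjugate addition to the ynoate down.

**Step 3**
Reactants: 4 benzyl 4-(but-2-ynoyloxy)-2-hydroxy-6-methylbenzoate; 5 (1Z)-1-methoxy-1,3-bis(trimethylsilyloxy)buta-1,3-diene
Product: 7 benzyl lecanorate [benzyl 4-(2,4-dihydroxy-6-methylbenzoyloxy)-2-hydroxy-6-methylbenzoate], via cyclohexadiene cycloadduct 6 (not isolated)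
Conditions: 5 (3 equiv), PhMe, 110 °C, sealed tube; then 1 M HCl, THF, 0 °C to rt
Reagents that add atoms: none
Why: Diels–Alder reaction of an alk-2-ynoate with a 1-alkoxy-1,3-bis(silyloxy)diene, the established resorcylate benzannulation; the nucleophilic CH2 terminus of 5 bonds to the methyl-bearing alkyne carbon, which places the carboxyl between OH and CH3. Acidic work-up cleaves the Si–O bonds, the hemiketal loses methanol and the dienone tautomerises to ring B; any silylation of the chelated OH by excess 5 is reversed at the same time.

**Step 4**
Reactants: 7 benzyl lecanorate; 3 but-2-ynoic acid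
Product: 8 benzyl 4-{[4-(but-2-ynoyloxy)-2-hydroxy-6-methylbenzoyl]oxy}-2-hydroxy-6-methylbenzoate
Conditions: DCC, DMAP (5 mol%), CH2Cl2, 0 °C to rt
Reagents that add atoms: none
Why: Steglich esterification as in step 2; of the three phenols of 7 only O4'–H is not chelated to an ortho ester carbonyl, so it should be acylated selectively.

**Step 5**
Reactants: 9 methyl 4-chloro-3-oxobutanoate
Product: 10 methyl 4-acetoxy-3-oxobutanoate
Conditions: KOAc, AcOH, DMF, rt
Reagents that add atoms: potassium acetate, CC(=O)[O-].[K+]
Why: SN2 displacement at a primary α-chloro ketone by acetate; the acetic acid buffer keeps the β-keto ester protonated and so suppresses self-alkylation.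

**Step 6**
Reactants: 10 methyl 4-acetoxy-3-oxobutanoate
Product: 11 (1Z,3Z)-4-acetoxy-1-methoxy-1,3-bis(trimethylsilyloxy)buta-1,3-diene
Conditions: TMSOTf (2.2 equiv), Et3N (2.5 equiv), Et2O, 0 °C to rt; non-aqueous isolation (pentane), used directly
Reagents that add atoms: trimethylsilyl trifluoromethanesulfonate, C[Si](C)(C)OS(=O)(=O)C(F)(F)F
Why: Soft enolisation (silyl triflate and amine) converts β-keto esters into 1-alkoxy-1,3-bis(silyloxy)-1,3-dienes in one pot without a strong base; C4–H, next to the ketone and the acetoxy group, is far more acidic than the acetate methyl, which should be left alone. The (3Z) geometry (O3 and O4 cis), expected for enolisation of an α-acyloxy ketone, places the acetoxy group on the outside of the s-cis diene.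

**Step 7**
Reactants: 8 benzyl 4-{[4-(but-2-ynoyloxy)-2-hydroxy-6-methylbenzoyl]oxy}-2-hydroxy-6-methylbenzoate; 11 (1Z,3Z)-4-acetoxy-1-methoxy-1,3-bis(trimethylsilyloxy)buta-1,3-diene
Product: 13 benzyl 5-O-acetylhiascate [benzyl ester of the target], via acetoxy cyclohexadiene cycloadduct 12 (not isolated)
Conditions: 11 (3 equiv), PhMe, 100 °C, sealed tube; then 0.5 M HCl, THF, 0 °C
Reagents that add atoms: none
Why: Normal-electron-demand Diels–Alder reaction: the aryl ynoate of 8 (LUMO lowered by the aryl ester) meets the tetra-oxygenated diene 11, whose largest HOMO coefficient lies at C4 (β to the silyl enol ether, δ to the ketene-acetal oxygens), so C4 bonds to the methyl-bearing β-carbon and C1 to the α-carbon of the ynoate. The closest known reaction type is the resorcylate synthesis from open-chain and macrocyclic alk-2-ynoates and 1-alkoxy-1,3-bis(silyloxy)- or 1,1-dialkoxy-3-silyloxy-buta-1,3-dienes, which gives exactly this orientation (carboxyl between O and alkyl). Ring A is closed intermolecularly as a six-membered carbocycle by a concerted, asynchronous [4+2] cycloaddition that forms C1–C2 and C5–C6. The two stereocentres of 12 (the future C2 and C5, OMe and OAc cis from suprafacial addition to the (1Z,3Z)-diene) are erased when the acidic work-up cleaves the Si–O bonds, the C2 hemiketal expels methanol and the dienone tautomerises to the arene; aromatisation by loss of acetic acid is not open, because C2 carries no hydrogen. The step needs regioselectivity (secured by the matched polarisation above), chemoselectivity (8 has one alkyne, and its aryl and benzyl esters are inert to a silyl ketene acetal without a Lewis acid) and positional integrity of the acetate (fixed by the diene carbon that carries it, so no choice between phenols arises). The chelated OH groups of 8 may be silylated by excess 11, and the work-up reverses this.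

**Step 8**
Reactants: 13 benzyl 5-O-acetylhiascate
Product: 14 5-O-acetylhiascic acid [4-{[4-(3-acetoxy-4,6-dihydroxy-2-methylbenzoyloxy)-2-hydroxy-6-methylbenzoyl]oxy}-2-hydroxy-6-methylbenzoic acid]
Conditions: H2 (1 atm), 10% Pd/C, EtOAc, rt
Reagents that add atoms: none
Why: Hydrogenolysis of the benzyl ester under neutral conditions; aryl esters and the aryl acetate are inert, and the absence of base excludes acetyl migration from O5 to O4 and decarboxylation.

## Compound list

1 | orsellinic acid (2,4-dihydroxy-6-methylbenzoic acid) | Cc1cc(O)cc(O)c1C(=O)O | starting material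
2 | benzyl orsellinate (benzyl 2,4-dihydroxy-6-methylbenzoate) | Cc1cc(O)cc(O)c1C(=O)OCc1ccccc1 | intermediate
3 | but-2-ynoic acid | CC#CC(=O)O | starting material
4 | benzyl 4-(but-2-ynoyloxy)-2-hydroxy-6-methylbenzoate | CC#CC(=O)Oc1cc(C)c(C(=O)OCc2ccccc2)c(O)c1 | intermediate
5 | (1Z)-1-methoxy-1,3-bis(trimethylsilyloxy)buta-1,3-diene | C=C(O[Si](C)(C)C)/C=C(\O[Si](C)(C)C)OC | starting material
6 | 4-[(benzyloxy)carbonyl]-3-hydroxy-5-methylphenyl 6-methoxy-2-methyl-4,6-bis(trimethylsilyloxy)cyclohexa-1,4-diene-1-carboxylate (racemic at C6, not isolated) | COC1(O[Si](C)(C)C)C=C(O[Si](C)(C)C)CC(C)=C1C(=O)Oc2cc(C)c(C(=O)OCc3ccccc3)c(O)c2 | intermediate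
7 | benzyl lecanorate (benzyl 4-[(2,4-dihydroxy-6-methylbenzoyl)oxy]-2-hydroxy-6-methylbenzoate) | Cc1cc(O)cc(O)c1C(=O)Oc1cc(C)c(C(=O)OCc2ccccc2)c(O)c1 | intermediate
8 | benzyl 4-{[4-(but-2-ynoyloxy)-2-hydroxy-6-methylbenzoyl]oxy}-2-hydroxy-6-methylbenzoate | CC#CC(=O)Oc1cc(C)c(C(=O)Oc2cc(C)c(C(=O)OCc3ccccc3)c(O)c2)c(O)c1 | intermediate
9 | methyl 4-chloro-3-oxobutanoate | COC(=O)CC(=O)CCl | starting material
10 | methyl 4-acetoxy-3-oxobutanoate | COC(=O)CC(=O)COC(C)=O | intermediate
11 | (1Z,3Z)-4-acetoxy-1-methoxy-1,3-bis(trimethylsilyloxy)buta-1,3-diene | CC(=O)O/C=C(\O[Si](C)(C)C)/C=C(\O[Si](C)(C)C)OC | intermediate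
12 | aryl 3-acetoxy-6-methoxy-2-methyl-4,6-bis(trimethylsilyloxy)cyclohexa-1,4-diene-1-carboxylate of 7 (racemic, 3-OAc and 6-OMe cis; relative configuration shown; not isolated) | CO[C@]1(O[Si](C)(C)C)C=C(O[Si](C)(C)C)[C@H](OC(C)=O)C(C)=C1C(=O)Oc2cc(C)c(C(=O)Oc3cc(C)c(C(=O)OCc4ccccc4)c(O)c3)c(O)c2 | intermediate
13 | benzyl 5-O-acetylhiascate (benzyl ester of the target) | CC(=O)Oc1c(O)cc(O)c(C(=O)Oc2cc(C)c(C(=O)Oc3cc(C)c(C(=O)OCc4ccccc4)c(O)c3)c(O)c2)c1C | intermediate
14 | 5-O-acetylhiascic acid | CC(=O)Oc1c(O)cc(O)c(C(=O)Oc2cc(C)c(C(=O)Oc3cc(C)c(C(=O)O)c(O)c3)c(O)c2)c1C | target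

## Step count and least certain steps

Total: 8 steps. Longest linear sequence: 6 steps (1, 2, 3, 4, 7, 8); the diene branch (steps 5 and 6) joins at step 7.

**Step 7 (key step).** A β-methyl ynoate is a sluggish dienophile, while diene 11 is thermally labile (1,5-silyl shift, acetyl transfer between O3 and O4 of the diene). Decomposition of the diene or scrambling of the acetate position may therefore outrun cycloaddition. In the work-up the doubly allylic acetate of the cycloadduct may solvolyse, or the ketal may collapse with loss of silanol instead of methanol and leave a 2-O-methyl ether.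

Fallback: classical fragment coupling, which sets out from 7 (acid partner made from 2) and comes back to the route at 14.
- Compound 2 is alkylated at the free O4 (BnBr, K2CO3, acetone, reflux) to benzyl 4-(benzyloxy)-2-hydroxy-6-methylbenzoate F1.
- Saponification (KOH, aqueous DMSO, 80 °C, then HCl) gives 4-(benzyloxy)-2-hydroxy-6-methylbenzoic acid F2.
- Elbs persulfate oxidation (K2S2O8, aqueous KOH, 0 °C to rt) hydroxylates para to the free phenol, at C5, through the aryl sulfate 4-(benzyloxy)-2-hydroxy-6-methyl-5-(sulfooxy)benzoic acid F3 (present as its potassium salt).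
- Hydrolysis of F3 in dilute HCl at 60 °C gives 4-(benzyloxy)-2,5-dihydroxy-6-methylbenzoic acid F4.
- Acetylation (Ac2O, pyridine, 0 °C, aqueous work-up) should occur at the only non-chelated phenol and give 5-acetoxy-4-(benzyloxy)-2-hydroxy-6-methylbenzoic acid F5.
- Steglich coupling of F5 with O4'–H of 7 (DCC, DMAP cat., CH2Cl2) gives the O4-benzyl ether of 13, compound F6.
- Hydrogenolysis of F6 (H2, Pd/C, EtOAc) removes both benzyl groups and gives 14.

**Step 6.** Over-silylation (enolisation of the acetate carbonyl by excess silyl triflate), incomplete second silylation, or formation of the (3E) isomer with the acetoxy group inside the diene would give a reagent that is impure or unreactive in step 7.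

Fallback: stepwise formation through an isolated intermediate and a kinetically controlled lithium dienolate instead of amine/triflate enolisation. It sets out from 10 and comes back at 11. Compound 10 is silylated once (TMSCl, Et3N, benzene, rt) to methyl (2Z)-4-acetoxy-3-(trimethylsilyloxy)but-2-enoate F7, which is purified by distillation. F7 is then deprotonated at C4 with LiN(SiMe3)2 (1.05 equiv, THF, −78 °C) and trapped on oxygen with TMSCl to give 11. Should 11 remain inaccessible, the fallback given for step 7 does not need it.

**Step 3.** The cycloaddition may be too slow at temperatures the diene survives, and proto-desilylation of 5 by the chelated phenol of 4 uses up reagent, so conversion may stall.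

Fallback: conventional depside formation, which sets out from 2 and comes back at 7.
- Compound 2 is fully benzylated (BnBr, K2CO3, DMF, 70 °C) to benzyl 2,4-bis(benzyloxy)-6-methylbenzoate F8.
- Saponification (KOH, aqueous DMSO, 90 °C, then HCl) gives 2,4-bis(benzyloxy)-6-methylbenzoic acid F9.
- Mixed-anhydride coupling of F9 with O4''–H of a second portion of 2 (trifluoroacetic anhydride, PhMe, rt) gives benzyl 4-{[2,4-bis(benzyloxy)-6-methylbenzoyl]oxy}-2-hydroxy-6-methylbenzoate F10.
- Hydrogenolysis (H2, Pd/C, EtOAc) gives lecanoric acid F11.
- Carboxyl-selective benzylation of F11 as in step 1 (BnBr, KHCO3, DMF, rt) returns 7.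

## Further compounds

F1 | step 7 | benzyl 4-(benzyloxy)-2-hydroxy-6-methylbenzoate | Cc1cc(OCc2ccccc2)cc(O)c1C(=O)OCc1ccccc1
F2 | step 7 | 4-(benzyloxy)-2-hydroxy-6-methylbenzoic acid | Cc1cc(OCc2ccccc2)cc(O)c1C(=O)O
F3 | step 7 | 4-(benzyloxy)-2-hydroxy-6-methyl-5-(sulfooxy)benzoic acid | Cc1c(OS(=O)(=O)O)c(OCc2ccccc2)cc(O)c1C(=O)O
F4 | step 7 | 4-(benzyloxy)-2,5-dihydroxy-6-methylbenzoic acid | Cc1c(O)c(OCc2ccccc2)cc(O)c1C(=O)O
F5 | step 7 | 5-acetoxy-4-(benzyloxy)-2-hydroxy-6-methylbenzoic acid | Cc1c(OC(C)=O)c(OCc2ccccc2)cc(O)c1C(=O)O
F6 | step 7 | benzyl 4-{[4-({3-acetoxy-4-(benzyloxy)-6-hydroxy-2-methylbenzoyl}oxy)-2-hydroxy-6-methylbenzoyl]oxy}-2-hydroxy-6-methylbenzoate | Cc1c(OC(C)=O)c(OCc2ccccc2)cc(O)c1C(=O)Oc1cc(C)c(C(=O)Oc2cc(C)c(C(=O)OCc3ccccc3)c(O)c2)c(O)c1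
F7 | step 6 | methyl (2Z)-4-acetoxy-3-(trimethylsilyloxy)but-2-enoate | COC(=O)/C=C(\O[Si](C)(C)C)COC(C)=O
F8 | step 3 | benzyl 2,4-bis(benzyloxy)-6-methylbenzoate | Cc1cc(OCc2ccccc2)cc(OCc2ccccc2)c1C(=O)OCc1ccccc1
F9 | step 3 | 2,4-bis(benzyloxy)-6-methylbenzoic acid | Cc1cc(OCc2ccccc2)cc(OCc2ccccc2)c1C(=O)O
F10 | step 3 | benzyl 4-{[2,4-bis(benzyloxy)-6-methylbenzoyl]oxy}-2-hydroxy-6-methylbenzoate | Cc1cc(OCc2ccccc2)cc(OCc2ccccc2)c1C(=O)Oc1cc(C)c(C(=O)OCc2ccccc2)c(O)c1
F11 | step 3 | lecanoric acid (4-[(2,4-dihydroxy-6-methylbenzoyl)oxy]-2-hydroxy-6-methylbenzoic acid) | Cc1cc(O)cc(O)c1C(=O)Oc1cc(C)c(C(=O)O)c(O)c1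
A1 | alternative 1 | 5-acetoxy-2,4-bis(benzyloxy)-6-methylbenzoic acid | Cc1c(OC(C)=O)c(OCc2ccccc2)cc(OCc2ccccc2)c1C(=O)O
A2 | alternative 1 | benzyl 4-{[4-({3-acetoxy-4,6-bis(benzyloxy)-2-methylbenzoyl}oxy)-2-hydroxy-6-methylbenzoyl]oxy}-2-hydroxy-6-methylbenzoate | Cc1c(OC(C)=O)c(OCc2ccccc2)cc(OCc2ccccc2)c1C(=O)Oc1cc(C)c(C(=O)Oc2cc(C)c(C(=O)OCc3ccccc3)c(O)c2)c(O)c1
A3 | alternative 2 | benzyl gyrophorate | Cc1cc(O)cc(O)c1C(=O)Oc1cc(C)c(C(=O)Oc2cc(C)c(C(=O)OCc3ccccc3)c(O)c2)c(O)c1
A4 | alternative 2 | benzyl hiascate | Cc1c(O)c(O)cc(O)c1C(=O)Oc1cc(C)c(C(=O)Oc2cc(C)c(C(=O)OCc3ccccc3)c(O)c2)c(O)c1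
A5 | alternative 3 | 1-(2,2-dimethyl-4-oxo-4H-1,3-dioxin-6-yl)-2,4-dioxopentan-3-yl acetate (racemic) | CC(=O)OC(C(C)=O)C(=O)CC1=CC(=O)OC(C)(C)O1
A6 | alternative 3 | O4'-(6-acetoxy-3,5,7-trioxooctanoyl) ester of 7 (racemic) | CC(=O)OC(C(C)=O)C(=O)CC(=O)CC(=O)Oc1cc(C)c(C(=O)Oc2cc(C)c(C(=O)OCc3ccccc3)c(O)c2)c(O)c1
A7 | alternative 3 | 6-(1-acetoxy-2-oxopropyl)-4-hydroxy-2H-pyran-2-one (racemic) | CC(=O)OC(C(C)=O)c1cc(O)cc(=O)o1
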